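Readings and results were generated by integration from invented constants, noise included.

The trap in this flask was to count nucleophile that had not become target as nucleophile still free to react. I kept the two apart, taking one nucleophile for each target.

| flask | electrophile | nucleophile | remark | time |
|---|---|---|---|---|
| gamma | 0.0067 M | 0.90 equiv | run made earlier |  |
| beta | 0.015 M | 0.90 equiv | run made earlier |  |
| delta | 0.010 M | 1.8 equiv | run made earlier |  |
| flask | 0.010 M | 0.900 equiv |  | 2.0 d |

- gamma (time / h: electrophile / %, target / %): 10.0: 28.8, 54.2; 20.0: 16.4, 62.1; 30.0: 12.8, 64.2; 40.0: 8.3, 66.0
- beta (time / h: electrophile / %, target / %): 5.00: 31.1, 53.1; 15.0: 11.9, 61.5; 25.0: 7.3, 64.7; 40.0: 0.2, 66.0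
- delta (time / h: electrophile / %, target / %): 10.0: 3.5, 87.5; 20.0: 0.5, 93.3; 30.0: 1.0, 93.9; 40.0: 0.6, 92.7

(standard deviation of a reading: 1 percentage point)

- part of the electrophile that has reacted at 2.0 d
- share of the unused nucleophile that is free and not bound as protonated nucleophile, at 2.0 d

I read beta's table from the bottom. Between its last two rows electrophile fell by 7.1 percentage points while target rose by 1.3 points, close to the scatter of 1 point, so I took target as levelling near 66.0%. Gamma's last row also shows 66.0%, with 8.3% of electrophile still there.

The charge of nucleophile minus the target, both as fractions of the electrophile charged, gave 24.0% for beta: this is the unused nucleophile. Delta's last row, from 1.8 equiv of nucleophile, gave 87.3%. For the flask, which shares beta's 0.900 equiv of nucleophile but not its electrophile concentration, I reckoned the same 24.0%. No column shows protonated nucleophile, so the split of that amount into free and bound stayed a guess.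

The forecast gave 96% reacted and 50% free: “about half is free, which is largely a guess”.

The flask gave 96.2% reacted and a free share of 13.9%.

    electrophile + nucleophile → acid set free + target (k = 0.0170 M⁻¹ s⁻¹)
    nucleophile + acid set free ⇌ protonated nucleophile, settled at all times (K = 1600 M⁻¹)
    2 electrophile → homo dimer (k = 0.00110 M⁻¹ s⁻¹)
    electrophile + acid set free → side product (k = 0.00130 M⁻¹ s⁻¹)

At 2.00 d the flask held target at 67.3%, so its unused nucleophile came to 22.7% against my 24.0%. Of that, 19.6% of the electrophile charged stood in the flask as protonated nucleophile, which is more than the 3.15% on the same basis still free. The neighbour flask with 2.20 equiv of nucleophile reached target at 95.3%, so the same subtraction gave 125% unused, and its free share was 33.7%.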